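**Plan**
Target: oxacyclotritriacontan-2-one, the 33-membered lactone of 32-hydroxydotriacontanoic acid (C32H62O2, one ring, no stereocentre). Atoms are counted from the lactone carbonyl C1 round to C32–O.
Enabling feature: C12 and C13 are adjacent, unfunctionalised ring CH2 groups. A sulfonyl bridge imagined between them gives a 34-membered 1-oxa-14-thia ring, which returns the 33-membered lactone ring when SO2 is expelled.
Cuts, in retrosynthetic order: C12–C13 (alkene, then Ramberg–Bäcklund); S–C13 (thiolate displacing bromide, the only macrocyclisation); the C1–O ester bond, which joins the C1–C12 and C13–C32 pieces.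
Forward: icosanedioic acid is reduced and monobrominated to the C13–C32 bromo alcohol and esterified with 12-sulfanyldodecanoic acid (C1–C12). The ester is closed at sulfur, chlorinated and oxidised, contracted, then hydrogenated.
Stereochemistry: nothing needs control. The chlorinated carbon is racemic and the alkene geometry is free, and both disappear before the end.

Key step: step 6

Assumption: NCS is not expected to distinguish the two SCH2 groups. The 15-chloro compounds drawn and numbered below (racemic, one enantiomer drawn) should therefore be accompanied by their 13-chloro regioisomers, carried along unseparated because both series converge on the same alkene.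

Step 1
Reactants: 1 icosanedioic acid
Product: 2 icosane-1,20-diol
Conditions: BH3·THF (3 equiv), THF, 0 °C to rt; H2O quench
Reagents that add atoms: none
Why: Borane reduction of carboxylic acids runs through soluble acyloxyboranes and should take both ends of the sparingly soluble C20 diacid cleanly to primary alcohols.

Step 2
Reactants: 2 icosane-1,20-diol
Product: 3 20-bromoicosan-1-ol
Conditions: 48% aq. HBr (1.2 equiv), toluene, reflux
Reagents that add atoms: hydrogen bromide, Br
Why: Two-phase monobromination of an alpha,omega-diol (SN2 on the protonated alcohol) is known to stop largely at the bromo alcohol in toluene, and the polar diol and the non-polar dibromide are easily separated from it.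

Step 3
Reactants: 3 20-bromoicosan-1-ol; 4 12-sulfanyldodecanoic acid
Product: 5 20-bromoicosyl 12-sulfanyldodecanoate
Conditions: p-TsOH·H2O (5 mol %), toluene, Dean–Stark reflux, Ar
Reagents that add atoms: none
Why: Fischer esterification with azeotropic water removal acylates the primary alcohol while the un-ionised thiol stays a spectator, being too poor a nucleophile under acid to displace bromide and thermodynamically disfavoured as an acyl acceptor, as in the routine preparation of mercaptoalkanoate esters.

Step 4
Reactants: 5 20-bromoicosyl 12-sulfanyldodecanoate
Product: 6 1-oxa-14-thiacyclotetratriacontan-2-one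
Conditions: Cs2CO3 (2 equiv), DMF, 55 °C, Ar; 5 in THF added by syringe pump over 24 h (final 2 mM)
Reagents that add atoms: none
Why: Cesium thiolate macrocyclisation (intramolecular SN2, 34-exo-tet) under pseudo-high dilution lets the soft, loosely ion-paired thiolate reach its own primary bromide before it meets a second molecule, and carbonate in an aprotic solvent generates no alkoxide that could cut the ester tether.

Step 5
Reactants: 6 1-oxa-14-thiacyclotetratriacontan-2-one
Product: 9 rac-15-chloro-1-oxa-14-thiacyclotetratriacontan-2-one 14,14-dioxide, via alpha-chloro sulfide 7 (not isolated), via alpha-chloro sulfoxide 8 (not isolated)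
Conditions: NCS (1.05 equiv), CH2Cl2, 0 °C to rt; then mCPBA (2.3 equiv), CH2Cl2, 0 °C to rt
Reagents that add atoms: N-chlorosuccinimide (NCS), O=C1CCC(=O)N1Cl; 3-chloroperoxybenzoic acid (mCPBA), OOC(=O)c1cccc(Cl)c1
Why: NCS chlorination of a dialkyl sulfide passes through the chlorosulfonium salt and a Pummerer-type thionium ion to the labile alpha-chloro sulfide, which the peracid oxidises at once through the sulfoxide to the stable sulfone; the new C–Cl stereocentre is racemic and is destroyed in step 6.

Step 6
Reactants: 9 rac-15-chloro-1-oxa-14-thiacyclotetratriacontan-2-one 14,14-dioxide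
Product: 11 (E)-oxacyclotritriacont-13-en-2-one, via trans-episulfone 10 (not isolated)
Conditions: t-BuOK (2.5 equiv), THF (0.01 M), −78 °C to 0 °C
Reagents that add atoms: none
Why: Ramberg–Bäcklund reaction run as a one-atom ring contraction, a transformation well known for cyclic and macrocyclic alpha-halo sulfones. tert-Butoxide reversibly deprotonates both carbons flanking sulfur, and the C12 carbanion expels chloride from C13 in a 3-exo-tet closure that creates the C12–C13 bond, and with it the 33-membered ring, inside episulfone 10; cheletropic, stereospecific loss of SO2 then leaves C12=C13 in 11. The only stereocentres formed are the two transient ones of 10, where equilibration of the carbanions under a strong base should favour the less crowded trans arrangement and hence the E alkene, although either geometry serves because step 7 erases it. The selectivity that matters is sulfone over lactone: the sulfone alpha protons are at least as acidic as those next to the ester, an ester enolate forms reversibly and finds no leaving group within reach, the bulky alkoxide adds sluggishly to the carbonyl in the cold, and dilution holds back intermolecular Claisen condensation. Dehydrochlorination to a vinyl sulfone should not intervene, since alpha-halo sulfones resist ordinary substitution and E2 pathways whereas the 1,3-elimination is intramolecular. Regiocontrol is not needed, as the 13-chloro isomer reaches 11 through the mirror-image sequence (carbanion at C13, chloride leaving C12).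

Step 7
Reactants: 11 (E)-oxacyclotritriacont-13-en-2-one
Product: 12 oxacyclotritriacontan-2-one
Conditions: H2 (1 atm), 10% Pd/C, EtOAc/THF, rt
Reagents that add atoms: none
Why: Heterogeneous catalytic hydrogenation of an unhindered 1,2-disubstituted alkene is fast at balloon pressure and leaves the lactone untouched, provided 11 has been freed of sulfur-containing traces by chromatography.

**Compound list**
1 | icosanedioic acid | OC(=O)CCCCCCCCCCCCCCCCCCC(=O)O | starting material
2 | icosane-1,20-diol | OCCCCCCCCCCCCCCCCCCCCO | intermediate
3 | 20-bromoicosan-1-ol | OCCCCCCCCCCCCCCCCCCCCBr | intermediate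
4 | 12-sulfanyldodecanoic acid (12-mercaptododecanoic acid) | OC(=O)CCCCCCCCCCCS | starting material
5 | 20-bromoicosyl 12-sulfanyldodecanoate | O=C(CCCCCCCCCCCS)OCCCCCCCCCCCCCCCCCCCCBr | intermediate
6 | 1-oxa-14-thiacyclotetratriacontan-2-one | O=C1CCCCCCCCCCCSCCCCCCCCCCCCCCCCCCCCO1 | intermediate
7 | rac-15-chloro-1-oxa-14-thiacyclotetratriacontan-2-one (15R enantiomer drawn) | O=C1CCCCCCCCCCCS[C@H](Cl)CCCCCCCCCCCCCCCCCCCO1 | intermediate
8 | rac-15-chloro-1-oxa-14-thiacyclotetratriacontan-2-one 14-oxide (15R drawn, both configurations at sulfur) | O=C1CCCCCCCCCCCS(=O)[C@H](Cl)CCCCCCCCCCCCCCCCCCCO1 | intermediate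
9 | rac-15-chloro-1-oxa-14-thiacyclotetratriacontan-2-one 14,14-dioxide (15R enantiomer drawn) | O=C1CCCCCCCCCCCS(=O)(=O)[C@H](Cl)CCCCCCCCCCCCCCCCCCCO1 | intermediate
10 | rac-trans-13-oxa-34-thiabicyclo[31.1.0]tetratriacontan-12-one 34,34-dioxide (episulfone across C12–C13, S,S enantiomer drawn) | O=C1CCCCCCCCCC[C@H]2[C@H](CCCCCCCCCCCCCCCCCCCO1)S2(=O)=O | intermediate
11 | (E)-oxacyclotritriacont-13-en-2-one | O=C1CCCCCCCCCC/C=C/CCCCCCCCCCCCCCCCCCCO1 | intermediate
12 | oxacyclotritriacontan-2-one | O=C1CCCCCCCCCCCCCCCCCCCCCCCCCCCCCCCO1 | target

Total step count: 7. Longest linear sequence: 7 (from 1).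

**Steps most likely to fail**

**Step 6.** The alkoxide may attack the lactone carbonyl (ring opening), or Claisen-type self-condensation may outrun the 1,3-elimination.
- The fallback sets out from 9 and gives up the ester on purpose.
- KOH in aqueous t-BuOH at 70 °C should saponify the lactone and run the Ramberg–Bäcklund extrusion on the open-chain carboxylate, which base cannot damage further.
- Acidification should give (Z)-32-hydroxydotriacont-12-enoic acid F1, since hydroxide bases favour the Z alkene.
- Shiina macrolactonisation (MNBA, DMAP, toluene, slow addition) then closes the 33-membered ring at the C1–O bond to (Z)-oxacyclotritriacont-13-en-2-one F2.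
- Hydrogenation under the conditions of step 7 rejoins the route at 12.

**Step 4.** Intermolecular S-alkylation (oligomerisation) or oxidative disulfide coupling may compete with ring closure.
- The fallback sets out from 3 (with 4) and makes the C–S bond first, at ordinary concentration.
- Alkylating the dianion of 4 (KOH, 2.1 equiv, EtOH/THF, 60 °C) with 3 should give, after acidification, 12-[(20-hydroxyicosyl)sulfanyl]dodecanoic acid F3.
- The 34-membered ring is then closed at the ester by Shiina macrolactonisation (MNBA, DMAP, CH2Cl2/toluene, slow addition), which comes back to the route at 6.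

**Step 5.** Over-chlorination, loss of HCl, or hydrolysis of the labile chloro sulfide may occur before the peracid arrives.
- The fallback sets out from 6 and introduces the halogen at the sulfoxide level.
- mCPBA (1.0 equiv, CH2Cl2, −40 °C) should give 1-oxa-14-thiacyclotetratriacontan-2-one 14-oxide F4.
- Alpha-chlorination of this sulfoxide (NCS, K2CO3, CH2Cl2, rt) comes back to the route at 8, now an isolable compound, which mCPBA takes on to 9.

**Further compounds**
F1 | step 6 | (Z)-32-hydroxydotriacont-12-enoic acid | OC(=O)CCCCCCCCCC/C=C\CCCCCCCCCCCCCCCCCCCO
F2 | step 6 | (Z)-oxacyclotritriacont-13-en-2-one | O=C1CCCCCCCCCC/C=C\CCCCCCCCCCCCCCCCCCCO1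
F3 | step 4 | 12-[(20-hydroxyicosyl)sulfanyl]dodecanoic acid | OC(=O)CCCCCCCCCCCSCCCCCCCCCCCCCCCCCCCCO
F4 | step 5 | 1-oxa-14-thiacyclotetratriacontan-2-one 14-oxide (racemic at sulfur) | O=C1CCCCCCCCCCCS(=O)CCCCCCCCCCCCCCCCCCCCO1
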